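**Retrosynthetic overview**

1. Ring numbering: C1(=O), C2(prenyl)2, C3(=O), C4(isobutyryl), C5(enol OH), C6(OH)(prenyl). The isobutyryl group at C4 is removed first (last-step C-acylation of a cyclic 1,3-dione). The oxygens on C5 and C6 are then tied into a pivalaldehyde acetal, a 1,3-dioxolane ring that is not in the target.
2. Key disconnection: C3–C4 and C1–C6 are cut together. This splits the carbocycle into 2,2-diprenylmalonyl dichloride (C1–C2–C3) and cis-(2R,5R)-2-tert-butyl-4-methylidene-5-prenyl-1,3-dioxolane (C4–C5–C6); forward, it is a [3+3] double C-acylation of the Effenberger type.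
3. Enabling feature: C2 is quaternary with two identical prenyl groups, so C1 and C3 are equivalent, non-enolisable acyl carbons (no regiochemistry, no ketene). C4 and C6 are the two α-carbons of the C5 carbonyl, and the vicinal O–C5/O–C6 pair fits a five-membered acetal whose tert-butyl-bearing carbon stores the chirality while C6 is planar.
4. The acetal partner comes from (R)-2-hydroxy-5-methylhex-4-enoic acid (methyl (R)-glycidate plus 2-methylprop-1-enyl Grignard reagent), via the dioxolanone and its methylenation. The dichloride comes from dimethyl malonate and prenyl bromide.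
5. Ring order: temporary dioxolane first, six-membered carbocycle second (key step), dioxolane cleaved third.

Key step: step 8

Assumption: the target is a β-triketone enol, so all its enol tautomers are taken as one compound and only the carbinol carbon C6 needs stereocontrol.

**Route**

Step 1
Reactants: 1 dimethyl malonate; 2 prenyl bromide (1-bromo-3-methylbut-2-ene)
Product: 3 dimethyl 2,2-bis(3-methylbut-2-en-1-yl)propanedioate
Conditions: NaH (2.3 equiv), 2 (2.3 equiv), THF/DMF, 0 °C → rt
Reagents that add atoms: none
Why: Double SN2 C-alkylation of the malonate enolate (malonic ester alkylation) with a reactive primary allylic bromide should go cleanly to the quaternary diester, and no stereocentre is formed.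

Step 2
Reactants: 3 dimethyl 2,2-bis(3-methylbut-2-en-1-yl)propanedioate
Product: 4 2,2-bis(3-methylbut-2-en-1-yl)propanedioic acid
Conditions: KOH (6 equiv), EtOH/H2O, reflux; then cold 2 M HCl to pH 2
Reagents that add atoms: KOH, [K+].[OH-]
Why: Saponification of the hindered diester needs forcing base, which the isolated trisubstituted alkenes tolerate, and cold acidification avoids decarboxylation of the dialkylmalonic acid.

Step 3
Reactants: 4 2,2-bis(3-methylbut-2-en-1-yl)propanedioic acid
Product: 5 2,2-bis(3-methylbut-2-en-1-yl)propanedioyl dichloride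
Conditions: 1-chloro-N,N,2-trimethylprop-1-en-1-amine (2.2 equiv), CH2Cl2, 0 °C → rt; bulb-to-bulb distillation
Reagents that add atoms: 1-chloro-N,N,2-trimethylprop-1-en-1-amine, CC(C)=C(Cl)N(C)C
Why: Acid chloride formation with an α-chloroenamine runs under neutral conditions without release of HCl, so the acid-sensitive prenyl double bonds should not be hydrochlorinated.

Step 4
Reactants: 6 methyl (2R)-oxirane-2-carboxylate (methyl (R)-glycidate); 7 2-methylprop-1-enylmagnesium bromide
Product: 8 methyl (2R)-2-hydroxy-5-methylhex-4-enoate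
Conditions: 7 (1.2 equiv, THF solution), CuI (10 mol %), THF, −40 → −20 °C; aq. NH4Cl
Reagents that add atoms: none
Why: Copper-catalysed SN2 opening of a terminal epoxide by an alkenyl Grignard reagent takes place at the unsubstituted CH2 of a glycidic ester faster than addition to the ester at low temperature, and the stereocentre is not touched, so the R configuration of 6 is carried into 8.

Step 5
Reactants: 8 methyl (2R)-2-hydroxy-5-methylhex-4-enoate
Product: 9 (2R)-2-hydroxy-5-methylhex-4-enoic acid
Conditions: LiOH (1.5 equiv), THF/H2O, 0 °C; then cold 1 M HCl to pH 3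
Reagents that add atoms: LiOH, [Li+].[OH-]
Why: Mild ester saponification at 0 °C, under which an α-hydroxy ester should not racemise.

Step 6
Reactants: 9 (2R)-2-hydroxy-5-methylhex-4-enoic acid; 10 pivalaldehyde (2,2-dimethylpropanal)
Product: 12 (2R,5R)-2-tert-butyl-5-(3-methylbut-2-en-1-yl)-1,3-dioxolan-4-one (cis), via bis-silyl hydroxy acid 11 (not isolated)
Conditions: Me3SiCl (2.3 equiv), Et3N (2.4 equiv), CH2Cl2, 0 °C → rt, salts filtered off; then 10 (1.3 equiv), Me3SiOTf (5 mol %), CH2Cl2, −78 → −30 °C; pyridine quench
Reagents that add atoms: Me3SiCl, C[Si](C)(C)Cl (its silyl groups stand only in 11)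
Why: Me3SiOTf-catalysed acetalisation of the bis-silylated hydroxy acid forms the 1,3-dioxolan-4-one at low temperature without Brønsted acid, which spares the prenyl group, and the resident stereocentre sets the new acetal centre cis to the prenyl group, the minor trans isomer being removed by chromatography.

Step 7
Reactants: 12 (2R,5R)-2-tert-butyl-5-(3-methylbut-2-en-1-yl)-1,3-dioxolan-4-one
Product: 13 (2R,5R)-2-tert-butyl-4-methylidene-5-(3-methylbut-2-en-1-yl)-1,3-dioxolane (cis)
Conditions: Cp2TiMe2 (2.2 equiv), toluene, 65 °C, dark; pentane, filtration through basic Al2O3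
Reagents that add atoms: Cp2TiMe2 (dimethyltitanocene), C[Ti](C)(C1C=CC=C1)C1C=CC=C1
Why: Petasis methylenation (thermally formed Cp2Ti=CH2, [2+2] addition and cycloreversion) converts lactone carbonyls, 1,3-dioxolan-4-ones included, into exocyclic enol ethers under neutral conditions, so neither stereocentre should epimerise.

Step 8
Reactants: 13 (2R,5R)-2-tert-butyl-4-methylidene-5-(3-methylbut-2-en-1-yl)-1,3-dioxolane; 5 2,2-bis(3-methylbut-2-en-1-yl)propanedioyl dichloride
Product: 16 (2S,3aR)-2-tert-butyl-3a,5,5-tris(3-methylbut-2-en-1-yl)-1,3-benzodioxole-4,6(3aH,5H)-dione, via vinylogous ester acid chloride 14 (not isolated), via dioxole dienolate 15 (not isolated)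
Conditions: 5 (1.5 equiv), i-Pr2NEt (4 equiv), CH2Cl2 (high dilution), 0 °C, slow addition of 13; then MgBr2·OEt2 (2.5 equiv), same flask, 0 °C → rt; aq. NaHCO3
Reagents that add atoms: none
Why: Proposed new method: the exocyclic enol ether carbon of 13 (future C4) attacks one of the two equivalent acid chloride carbons of 5 and loses HCl to the amine to give the vinylogous ester 14 as an E/Z mixture, after which MgBr2-assisted soft enolisation removes the only acidic proton left, the one on the prenyl-bearing dioxolane carbon (future C6), and the planar 2-tert-butyl-1,3-dioxole dienolate 15 closes onto the second acid chloride. The closest known reaction types are the Effenberger annulation of enol ethers with malonyl dichloride, the MgBr2·OEt2/i-Pr2NEt soft-enolisation C-acylation of ketones with acid chlorides, and the alkylation and acylation of 2-tert-butyl-1,3-dioxolan-4-one enolates; new are the dialkylmalonyl dichloride that cannot react through a ketene, the vinylogous site of the second acylation and the relay of chirality through the acetal carbon. The carbocycle is closed in the 6-(enolendo)-exo-trig mode, and closure through the enolate oxygen or through C4 would give four-membered rings, so the tether itself enforces C-acylation at C6. The quaternary carbinol centre is controlled by the acetal carbon alone: the tert-butyl group shields one face of the flat dioxole, the acyl carbon enters on the opposite face and takes the place of the departed hydrogen (self-regeneration of the stereocentre with overall retention, R at C6), and both alkene isomers of 14, both enolate geometries (which interconvert by reversible proton transfer) and any epimer at the prenyl-bearing carbon are funnelled through the same 15. The step needs one acylation per molecule of 5 before ring closure, which slow addition of 13 to an excess of dilute 5 secures, and it needs no regiocontrol because the quaternary C2 makes both acyl termini equivalent and non-enolisable. Strong aluminium, titanium or silver Lewis acids are left out because they would set off a Petasis–Ferrier type rearrangement of 13 or acylation of the prenyl double bonds.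

Step 9
Reactants: 16 (2S,3aR)-2-tert-butyl-3a,5,5-tris(3-methylbut-2-en-1-yl)-1,3-benzodioxole-4,6(3aH,5H)-dione
Product: 17 (6R)-5,6-dihydroxy-2,2,6-tris(3-methylbut-2-en-1-yl)cyclohex-4-ene-1,3-dione
Conditions: 1 M aq. HCl, THF, 0 °C → rt
Reagents that add atoms: water, O
Why: Acid hydrolysis of a vinylogous ester, in which water adds to the protonated β-alkoxy enone carbon, the ring oxygen leaves and the resulting hemiacetal sheds pivalaldehyde, should run under conditions too mild for prenyl cyclisation, and the quaternary carbinol centre cannot epimerise.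

Step 10
Reactants: 17 (6R)-5,6-dihydroxy-2,2,6-tris(3-methylbut-2-en-1-yl)cyclohex-4-ene-1,3-dione; 18 isobutyryl chloride (2-methylpropanoyl chloride)
Product: 20 (6R)-5,6-dihydroxy-2,2,6-tris(3-methylbut-2-en-1-yl)-4-(2-methylpropanoyl)cyclohex-4-ene-1,3-dione, via enol isobutyrate 19 (not isolated)
Conditions: 18 (1.05 equiv), Et3N (2.5 equiv), CH2Cl2, 0 °C; then 4-(dimethylamino)pyridine (DMAP, 20 mol %), rt; cold 0.5 M HCl
Reagents that add atoms: none
Why: O-acylation of the enolised 1,3-dione followed by DMAP-catalysed O-to-C acyl transfer, the standard route to 2-acylcyclohexane-1,3-diones, is driven by formation of the strongly acidic chelated β-triketone, while the hindered tertiary hydroxyl should be left alone and the stereocentre is untouched.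

**Compound list**

1 | dimethyl malonate | COC(=O)CC(=O)OC | starting material
2 | prenyl bromide (1-bromo-3-methylbut-2-ene) | CC(C)=CCBr | starting material
3 | dimethyl 2,2-bis(3-methylbut-2-en-1-yl)propanedioate | COC(=O)C(CC=C(C)C)(CC=C(C)C)C(=O)OC | intermediate
4 | 2,2-bis(3-methylbut-2-en-1-yl)propanedioic acid | OC(=O)C(CC=C(C)C)(CC=C(C)C)C(=O)O | intermediate
5 | 2,2-bis(3-methylbut-2-en-1-yl)propanedioyl dichloride | ClC(=O)C(CC=C(C)C)(CC=C(C)C)C(=O)Cl | intermediate
6 | methyl (2R)-oxirane-2-carboxylate | COC(=O)[C@H]1CO1 | starting material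
7 | 2-methylprop-1-enylmagnesium bromide | CC(C)=C[Mg]Br | starting material
8 | methyl (2R)-2-hydroxy-5-methylhex-4-enoate | COC(=O)[C@H](O)CC=C(C)C | intermediate
9 | (2R)-2-hydroxy-5-methylhex-4-enoic acid | OC(=O)[C@H](O)CC=C(C)C | intermediate
10 | pivalaldehyde (2,2-dimethylpropanal) | CC(C)(C)C=O | starting material
11 | trimethylsilyl (2R)-5-methyl-2-(trimethylsilyloxy)hex-4-enoate | C[Si](C)(C)OC(=O)[C@H](O[Si](C)(C)C)CC=C(C)C | intermediate
12 | (2R,5R)-2-tert-butyl-5-(3-methylbut-2-en-1-yl)-1,3-dioxolan-4-one (cis) | O=C1O[C@H](C(C)(C)C)O[C@@H]1CC=C(C)C | intermediate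
13 | (2R,5R)-2-tert-butyl-4-methylidene-5-(3-methylbut-2-en-1-yl)-1,3-dioxolane (cis) | C=C1O[C@H](C(C)(C)C)O[C@@H]1CC=C(C)C | intermediate
14 | 4-[(2R,5R)-2-tert-butyl-5-(3-methylbut-2-en-1-yl)-1,3-dioxolan-4-ylidene]-2,2-bis(3-methylbut-2-en-1-yl)-3-oxobutanoyl chloride (E/Z mixture at the exocyclic double bond) | ClC(=O)C(CC=C(C)C)(CC=C(C)C)C(=O)C=C1O[C@H](C(C)(C)C)O[C@@H]1CC=C(C)C | intermediate
15 | 4-[(2R)-2-tert-butyl-5-(3-methylbut-2-en-1-yl)-1,3-dioxol-4-yl]-3-hydroxy-2,2-bis(3-methylbut-2-en-1-yl)but-3-enoyl chloride (magnesium dienolate, drawn as the dienol; interconverting enol geometries) | ClC(=O)C(CC=C(C)C)(CC=C(C)C)C(O)=CC1=C(CC=C(C)C)O[C@@H](C(C)(C)C)O1 | intermediate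
16 | (2S,3aR)-2-tert-butyl-3a,5,5-tris(3-methylbut-2-en-1-yl)-1,3-benzodioxole-4,6(3aH,5H)-dione (tert-butyl cis to the angular prenyl group) | CC(C)=CCC1(CC=C(C)C)C(=O)C=C2O[C@H](C(C)(C)C)O[C@@]2(CC=C(C)C)C1=O | intermediate
17 | (6R)-5,6-dihydroxy-2,2,6-tris(3-methylbut-2-en-1-yl)cyclohex-4-ene-1,3-dione | CC(C)=CCC1(CC=C(C)C)C(=O)C=C(O)[C@](O)(CC=C(C)C)C1=O | intermediate
18 | isobutyryl chloride | CC(C)C(=O)Cl | starting material
19 | (4R)-4-hydroxy-4,6,6-tris(3-methylbut-2-en-1-yl)-3,5-dioxocyclohex-1-en-1-yl 2-methylpropanoate (drawn as the enol ester remote from the carbinol; the other enol ester converges on the same product) | CC(C)=CCC1(CC=C(C)C)C(OC(=O)C(C)C)=CC(=O)[C@](O)(CC=C(C)C)C1=O | intermediate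
20 | (6R)-5,6-dihydroxy-2,2,6-tris(3-methylbut-2-en-1-yl)-4-(2-methylpropanoyl)cyclohex-4-ene-1,3-dione | CC(C)=CCC1(CC=C(C)C)C(=O)C(C(=O)C(C)C)=C(O)[C@](O)(CC=C(C)C)C1=O | target

**Step count**

Total steps: 10.
Longest linear sequence: 7 steps (steps 4 to 10, from 6).

**Steps most likely to fail**

**Step 8 (proposed new method).**
- The first acylation may be sluggish, because the hindered acid chloride cannot react through a ketene.
- Both acid chloride ends may be captured by two molecules of enol ether.
- γ-Deprotonation may fail.
- The acetal may ionise while C6 is planar, which would erode the enantiopurity.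

The fallback uses known chemistry only, sets out from 12 and 5, and comes back at 17. The lithium enolate of 12 (LiN(i-Pr)2, THF, −78 °C) is added to 5. C-acylation anti to the tert-butyl group, the classical use of such dioxolanone enolates, should give 3-[(2R,5S)-2-tert-butyl-5-(3-methylbut-2-en-1-yl)-4-oxo-1,3-dioxolan-5-yl]-2,2-bis(3-methylbut-2-en-1-yl)-3-oxopropanoyl chloride F1. Me2CuLi (Et2O, −78 °C, cuprate ketone synthesis) then converts the remaining acid chloride into 1-[(2R,5S)-2-tert-butyl-5-(3-methylbut-2-en-1-yl)-4-oxo-1,3-dioxolan-5-yl]-2,2-bis(3-methylbut-2-en-1-yl)butane-1,3-dione F2, at which stage material derived from surplus 5 is removed. LiN(SiMe3)2 (THF, −78 → 0 °C) deprotonates the only enolisable position of F2, the methyl group, and the enolate closes on the lactone carbonyl (Dieckmann-type condensation, 6-exo-trig). The expelled hemiacetal alkoxide sheds pivalaldehyde, and acidic work-up gives 17. The ring bonds C1–C6 and C4–C5 are then made in separate steps, and 13 and 16 are bypassed.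

**Step 10.**
- The tertiary hydroxyl may be acylated.
- The O-to-C transfer may stall at a carbon whose two neighbouring ring carbonyl carbons (C3 and C5) each adjoin a quaternary carbon (C2 and C6).
- The amine base may start an α-ketol ring contraction.

The fallback sets out from 17 and comes back at 20, and it masks the carbinol so that neither its acylation nor the α-ketol shift is possible. Persilylation (Et3SiOTf, 2,6-lutidine, CH2Cl2, −78 → 0 °C) gives (6R)-2,2,6-tris(3-methylbut-2-en-1-yl)-5,6-bis(triethylsilyloxy)cyclohex-4-ene-1,3-dione F3. Aqueous work-up strips the labile enol silyl ether and leaves (6R)-5-hydroxy-2,2,6-tris(3-methylbut-2-en-1-yl)-6-(triethylsilyloxy)cyclohex-4-ene-1,3-dione F4. O-acylation with 18 and acyl transfer as in step 10 give (6R)-5-hydroxy-2,2,6-tris(3-methylbut-2-en-1-yl)-4-(2-methylpropanoyl)-6-(triethylsilyloxy)cyclohex-4-ene-1,3-dione F5. Buffered HF·pyridine (THF, 0 °C) then frees 20.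

**Step 4.**
- The Grignard reagent may add to the ester carbonyl.
- Halide may open the epoxide in competition with the copper-catalysed opening.

The fallback sets out from 6 and comes back at 9, and it removes the ester before the C–C bond is made. KOH (1.0 equiv, EtOH, 0 °C) precipitates potassium (2R)-oxirane-2-carboxylate F6, whose carboxylate is inert to organometallic addition. Opening at the CH2 terminus with 7 (2.5 equiv) and CuI (20 mol %) in THF (−30 → 0 °C), followed by cold acidification, gives 9 directly, so that step 5 is no longer needed.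

**Further compounds**

F1 | step 8 | 3-[(2R,5S)-2-tert-butyl-5-(3-methylbut-2-en-1-yl)-4-oxo-1,3-dioxolan-5-yl]-2,2-bis(3-methylbut-2-en-1-yl)-3-oxopropanoyl chloride | O=C1O[C@H](C(C)(C)C)O[C@@]1(CC=C(C)C)C(=O)C(CC=C(C)C)(CC=C(C)C)C(=O)Cl
F2 | step 8 | 1-[(2R,5S)-2-tert-butyl-5-(3-methylbut-2-en-1-yl)-4-oxo-1,3-dioxolan-5-yl]-2,2-bis(3-methylbut-2-en-1-yl)butane-1,3-dione | O=C1O[C@H](C(C)(C)C)O[C@@]1(CC=C(C)C)C(=O)C(CC=C(C)C)(CC=C(C)C)C(C)=O
F3 | step 10 | (6R)-2,2,6-tris(3-methylbut-2-en-1-yl)-5,6-bis(triethylsilyloxy)cyclohex-4-ene-1,3-dione | CC(C)=CCC1(CC=C(C)C)C(=O)C=C(O[Si](CC)(CC)CC)[C@](O[Si](CC)(CC)CC)(CC=C(C)C)C1=O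
F4 | step 10 | (6R)-5-hydroxy-2,2,6-tris(3-methylbut-2-en-1-yl)-6-(triethylsilyloxy)cyclohex-4-ene-1,3-dione | CC(C)=CCC1(CC=C(C)C)C(=O)C=C(O)[C@](O[Si](CC)(CC)CC)(CC=C(C)C)C1=O
F5 | step 10 | (6R)-5-hydroxy-2,2,6-tris(3-methylbut-2-en-1-yl)-4-(2-methylpropanoyl)-6-(triethylsilyloxy)cyclohex-4-ene-1,3-dione | CC(C)=CCC1(CC=C(C)C)C(=O)C(C(=O)C(C)C)=C(O)[C@](O[Si](CC)(CC)CC)(CC=C(C)C)C1=O
F6 | step 4 | potassium (2R)-oxirane-2-carboxylate | [K+].[O-]C(=O)[C@H]1CO1
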